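(The earlier runs and the new flask were computed with made-up constants, and the scatter is random.)

In a closed, stirred vessel of constant volume, held at one temperature, we start from c(substrate) = 20 mM with 1.50 equiv of reagent and add initiator at different loadings.

the same everywhere: substrate 20 mM
- red: reagent 1.5 equiv; initiator 4.4 mol%; run made earlier
- ochre: reagent 1.5 equiv; initiator 30 mol%; run made earlier
- south: reagent 1.50 equiv; initiator 5 mol%; time 30 min
- west: reagent 1.50 equiv; initiator 10 mol%; time 30 min
- north-east: reagent 1.50 equiv; initiator 20 mol%; time 30 min
- south-west: reagent 1.50 equiv; initiator 40 mol%; time 30 min

| run | time / min | target / % | substrate / % |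
|---|---|---|---|
| red | 2.00 | 23.9 | 75.5 |
| red | 5.00 | 50.8 | 47.0 |
| red | 10.0 | 81.9 | 15.1 |
| red | 15.0 | 95.9 | 0.3 |
| red | 20.0 | 96.0 | 0.1 |
| ochre | 2.00 | 57.8 | 36.6 |
| ochre | 5.00 | 89.9 | 0 |
| ochre | 10.0 | 90.8 | 0 |
| ochre | 15.0 | 90.8 | 0 |
| ochre | 20.0 | 90.2 | 0 |

(each reading ± 0.3 percentage points)

- amount of target at the end, in percent of the substrate charged for south, west, north-east, south-west, in this order
- how that number moves from the first to the last of them (falls all the way / rises, then falls / hardly changes / falls, then rises / rises all the way)

We begin with a balance. Reagent is charged in excess, so substrate is the limiting reagent, and each percent of it charged must be found as substrate, as target, or as something we do not read. Call this last part the lost share. In red at 20.0 min, substrate reads 0.1%, less than the scatter of 0.3 percentage points, and target reads 96.0%, so the lost share is 4.00%. In ochre, substrate reads 0% from 5.00 min on, and the mean target gives a lost share of 9.57%. In both runs target hardly changes once substrate has reached these readings, so over those times the lost share does not grow, and red and ochre differ in their charges by the loading of initiator.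

Going from red to ochre multiplies the loading by 6.82 but the lost share by 2.39. We therefore describe the two readings by a power law and define the loss order, the power of the loading to which the lost share rises: 0.455. Red reads substrate 0.3% at 15.0 min, earlier than the 30 min allowed; ochre, at its higher loading, reads less substrate than red at 2.00 min, and each new flask has a higher loading than red, so we expect each to reach its plateau. Scaling the lost share of red by this power, our own reckoning gives target of 95.8%, 94.2%, 92.0% and 89.1%.

The forecast gives 95.8%, 94.5%, 92.3% and 88.4%, so that target falls all the way, and its ground is “The loss is set by the initiator”. It lies above our reckoning at 10 mol% and below it at 40 mol%.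

The flasks give 95.7%, 94.0%, 91.9% and 89.1%, and target falls all the way; the forecast stands within its margin.

    reagent + first chain carrier → target + second chain carrier (k = 20000 M⁻¹ s⁻¹)
    substrate + initiating radical → capped initiator + first chain carrier (k = 8.80 × 10⁵ M⁻¹ s⁻¹)
    first chain carrier → ended carrier (k = 230 min⁻¹)
    initiator → 2 initiating radical (k = 0.0460 min⁻¹)
    substrate + second chain carrier → by-product + first chain carrier (k = 18000 M⁻¹ s⁻¹)
    2 first chain carrier → ended chains (k = 9.60 × 10⁷ M⁻¹ s⁻¹)

In south at 4.23 min, substrate has a half-life of 4.0 min by its step with second chain carrier, shorter than the 15 min of initiator by its own decay. At 15.0 min south already holds substrate 0% and target 95.7%, with 50.2% of its initiator charge left. South lost 4.30%, and scaling this by the loss order gives an estimate of 11.1% for south-west. At 30.0 min south-west holds 0.864% as ended carrier and 10.0% as ended chains, together 10.9% of the substrate charged.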